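## Structural features

The target (C26H38O5) is made of two rings joined by one methylene carbon: ring A, a dearomatised acylphloroglucinol written as a 3,5-dihydroxycyclohexa-2,4-dien-1-one with a 2-methylpropanoyl group on C2, and ring B, a cyclopentane of monoterpene type. Ring A has a single stereocentre, the all-carbon quaternary C6 (methyl, prenyl) between C1=O and the enolic C5; it is stereogenic only because C2 carries the acyl group and C4 the methylene link. Ring B has three contiguous stereocentres: the tertiary methyl carbinol C2' (R), the methine C1' (S) that holds the link, and the isopropenyl methine C5' (R); the link is trans to isopropenyl and to the carbinol methyl and cis to the hydroxyl. The ring A centre lies four bonds from the nearest ring B centre, across a freely rotating CH2, so ring B cannot control it. Fragile elements are the acidic, chelating β-triketone enol (O-alkylation, over-alkylation, ketalisation with the nearby tertiary hydroxyl), the tertiary alcohol (an aldol that can revert or dehydrate once the link carbon is at the aldehyde level), and the isopropenyl and prenyl alkenes (no strong acid, no hydrogenation). The real difficulty is twofold: the ring B triad in one absolute sense, and an isolated quaternary centre that needs an external chiral influence. The key step uses the array C2'(OH)(CH3)–C1'–C5'(isopropenyl): with a formyl-level carbon on C1', C1' is an enal α-carbon, C5' the β-carbon and C2' a methyl ketone carbon, so a Michael addition at C5' followed by an aldol from C1' to C2' closes ring B across the C4'–C5' and C1'–C2' bonds.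

## Logic of the disconnections

18 to 11 and 16. The bond cut joins the exocyclic CH2 to ring A C4. This carbon is the nucleophilic position of a vinylogous acid and the CH2 maps onto an aldehyde carbon, so the bond is that of a reductive alkylation. The cut separates the two stereochemically independent halves (three centres in 11, one in 16) and makes the route convergent. The forward step must condense and reduce under near-neutral conditions that a tertiary β-hydroxy aldehyde tolerates, and must stop at mono-alkylation.

16 to 14 and 15. The bond cut joins the quaternary carbon to the prenyl CH2. Cutting here restores aromaticity and removes the only stereocentre of the fragment. The forward step has to alkylate carbon and not oxygen, the methyl-bearing ring carbon and not the free one, the unsubstituted allyl terminus, and one enantioface; only a chiral catalyst can supply the last.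

14 to 12 and 13. The aryl–carbonyl bond is cut. The two free ring positions of 12 are equivalent, so no regiochemical question arises. The forward step must stop after one acylation.

11 back to 8 through 10 and 9. No skeletal bond is cut. The two C–H bonds of the ring CH2 next to the isopropenyl methine are traced back to two C–S bonds, and the formyl group is taken through the alcohol level. The sulfonyl groups are the removable activators that make this carbon a carbanion for ring construction. The alcohol detour is needed because electron-transfer cleavage of C–S in a basic medium would reduce an aldehyde and open the aldol. The reductant must spare isolated alkenes, and the re-oxidation must stop at the aldehyde without epimerisation.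

8 to 3 and 6. Two bonds are cut: isopropenyl methine to the disulfonyl carbon, and formyl-bearing methine to the carbinol carbon. This removes the ring and all three stereocentres at once and leaves two achiral fragments of six and four carbons. The forward step needs β-attack on a dienyl iminium ion, one enantioface, a ring closure faster than the side reactions of a β-sulfonyl ketone, and equilibration of the two aldol centres to the required relative configuration.

3 to 1 and 2. The C2=C3 double bond is cut (carbonyl olefination). The forward step must give the E-alkene and stop after one homologation.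

6 to 4 and 5. The C3–C4 bond is cut (alkylation of a doubly stabilised carbanion). The forward step must stop at mono-alkylation.

## Other disconnections considered

Alternative 1: The cut removes both exocyclic C–C bonds at the two adjacent methines of ring B (isopropenyl-to-ring and ring-to-CH2) and leaves a five-membered enone. Forward, the isopropenyl group of alane A3 is transferred to the β-carbon of enone A2 under Cu(OTf)2 A5 and a chiral phosphoramidite, and the aluminium enolate is benzylated in the same flask by bromide A4 to give the trans ketone A1.
- In favour: the ring is bought; two skeletal bonds and two stereocentres arise in one operation (trans by alkylation anti to the new substituent); the whole carbon framework of ring A arrives as a protected arene, so no fragment coupling is needed. Addition of a methyl nucleophile anti to the benzyl group should then complete the triad.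
- Against: aluminium enolates are sluggish towards alkyl halides and usually need conversion to an ate complex; the electron-rich bromide A4 ionises easily; transfer of an α-branched alkenyl group to a five-membered enone is among the less selective cases of this reaction. The endgame needs acidic removal of three acetal groups beside a tertiary alcohol and an isopropenyl group (dehydration, phenol addition to the alkene), then C-acylation and a dearomatising prenylation on the complete molecule, so the ring A centre is set late.
- Comparison: on step economy this plan is at least the equal of the chosen one and probably shorter (about five operations in its longest line against six). Its key bonds form irreversibly, an advantage over the reversible conjugate addition used here. It equals the chosen key step in skeletal bonds formed (two) but closes no ring and sets one stereocentre fewer, and it carries the acid-sensitive ring B through deprotection and acylation, which the chosen plan avoids by attaching a finished ring A.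

Alternative 2: The cut takes the bond between the future CH2 carbon and the ring B methine together with the carbinol C–O bond; ring B becomes a trisubstituted cyclopentene and the link carbon a nitrile oxide carbon. Forward, the hindered nitrile oxide A7 adds to the (R)-cyclopentene A8, oxygen to the methyl-bearing carbon and anti to the silyloxypropyl group, to give the cis-fused isoxazoline A6.
- In favour: absolute configuration comes from the terpene pool; both new centres are set by a concerted, irreversible cycloaddition under substrate control; the cis relation of C–O and C–C is enforced by ring fusion; the isoxazoline is a masked aldol that cannot revert or eliminate. In predictability and in robustness of the intermediate this is better than the chosen plan.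
- Against: trisubstituted cyclopentenes are slow dipolarophiles. After the key step the route needs N–O cleavage to a β-hydroxy aryl ketone, removal of the ketone oxygen without dehydrating or cleaving that aldol, dehydration of one of two tertiary alcohols to isopropenyl rather than isopropylidene, deprotection, acylation and dearomatising prenylation.
- Comparison: mechanistically simpler than the chosen cascade, but ring A's link carbon arrives at the wrong oxidation level and isopropenyl in masked form. Step economy is clearly worse (at least eight operations after the key step against four), and the ring A centre is again set late on the full molecule.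

Alternative 3: The cut takes the carbinol-carbon-to-methine bond of ring B back to a six-membered ring in which the link carbon is a ring member. Forward, the epoxy silyl ether A10 is activated by methylaluminium bis(4-bromo-2,6-di-tert-butylphenoxide) A11; the epoxide opens at C3, the silyloxy-bearing C1 shifts from C2 to C3 anti to the departing oxygen, and C2 is expelled as the formyl group of A9.
- In favour: the C10 skeleton, the isopropenyl group and its stereocentre come from the terpene pool; the shift is stereospecific; A9 is the triethylsilyl ether of 11 and is already protected against retro-aldol. About three operations from a dienol (directed epoxidation, silylation, rearrangement) replace the six that lead to 11. In step economy and in certainty of absolute configuration this is the better route to ring B, and it would feed the same coupling with 16.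
- Against: the epoxide must ionise at a secondary, non-stabilised carbon, where hydride shift to a ketone competes. The isopropenyl alkene sits two bonds from the developing cation, and more than one equivalent of a bulky aluminium Lewis acid is needed. A single diastereomer of the epoxy alcohol (epoxide cis to oxygen, trans to isopropenyl) is required, and only one enantiomeric series is cheap.
- Comparison: the chosen plan uses only achiral materials, is catalytic in the chiral source, reaches either enantiomer and lets the relative configuration correct itself by equilibration. It pays for this with desulfonylation and redox steps and with a reversible conjugate addition at a hindered site.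

Key step: step 3

Remark (catalyst sense, step 3): on the steric-shielding model of diarylprolinol silyl ethers the (5R) centre of 8 requires the (R)-configured amine; 8 then matches ring B of 18 centre for centre and its structure needs no correction.
Assumption (step 8): the ligand enantiomer is the one that gives the configuration drawn; the sense of induction on this substrate cannot be predicted with confidence, and is to be established in a test run.
Assumption (tautomers): ring A of 16, 17 and 18 is written in the tautomer of the target drawing, to which the descriptor (6R) refers; the spatial arrangement at the quaternary carbon does not depend on the tautomer.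

## Steps

Step 1
Reactants: 1 methacrolein (2-methylprop-2-enal); 2 (formylmethylene)triphenylphosphorane
Product: 3 (E)-4-methylpenta-2,4-dienal
Conditions: 1 (3 equiv), toluene, 70 °C, sealed vessel, trace hydroquinone; distil
Reagents that add atoms: none
Why: Wittig olefination with a stabilised formyl ylide should give the E-enal; the excess of the more electrophilic aldehyde 1 limits a second homologation of the vinylogous product.

Step 2
Reactants: 4 bis(phenylsulfonyl)methane; 5 chloroacetone (1-chloropropan-2-one)
Product: 6 4,4-bis(phenylsulfonyl)butan-2-one
Conditions: K2CO3, DMF, 0 °C → rt (4 in slight excess)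
Reagents that add atoms: none
Why: SN2 alkylation of a soft, doubly stabilised carbanion by a reactive α-chloro ketone; the product rests as its own carbanion, which slows a second alkylation and protects the β-sulfonyl ketone from loss of sulfinate.

Step 3
Reactants: 3 (E)-4-methylpenta-2,4-dienal; 6 4,4-bis(phenylsulfonyl)butan-2-one
Product: 8 (1S,2R,5R)-2-hydroxy-2-methyl-4,4-bis(phenylsulfonyl)-5-(prop-1-en-2-yl)cyclopentane-1-carbaldehyde, via open-chain Michael adduct 7 (not isolated)
Conditions: (R)-2-[diphenyl(trimethylsilyloxy)methyl]pyrrolidine (20 mol %), NaOAc (20 mol %), 3 (1.5 equiv), toluene, 0 °C → rt; rapid filtration through silica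
Reagents that add atoms: none
Why: The (R)-amine and 3 form an E-configured, s-trans dienyl iminium ion; the carbanion of 6 adds to its β-carbon on the face not covered by the diphenyl(silyloxy)methyl group and gives the catalyst-bound enamine of 7. The enamine α-carbon then attacks the tethered methyl ketone and closes the cyclopentane by a 5-exo-trig aldol in the enolexo mode (carbonyl oxygen and the enamine C–N carbon both end up outside the ring), and hydrolysis of the resulting iminium ion releases 8 and the amine. The closest known reaction type is the iminium–enamine domino Michael/aldol (3+2) annulation of enals with ketone-bearing carbon acids under diarylprolinol silyl ethers, together with the conjugate addition of bis(sulfonyl)methanes to enals under the same catalysts. The isopropenyl-bearing centre (5R) is set by the catalyst: on the shielding model the (S)-amine would deliver the nucleophile to the opposite face, so the (R)-amine is required. The formyl-bearing centre (1S) is under thermodynamic control, because aldol and enamine formation are reversible and the formyl group settles trans to the adjacent isopropenyl group. The carbinol centre (2R) follows from the same equilibrium, which favours the hydroxyl cis to the formyl group (internal hydrogen bond) and the methyl group trans to it. The step needs β- rather than δ-attack: the β-carbon is the most electrophilic position next to the iminium nitrogen, only the β-adduct can cyclise and so leave the equilibrium, and a δ-adduct can revert through its dienamine. It also needs ring closure to outrun sulfinate loss from the β-sulfonyl ketone and dehydration of the tertiary aldol, which the gem-disulfonyl effect on cyclisation, the absence of a Brønsted acid co-catalyst and the low temperature are meant to secure.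

Step 4
Reactants: 8 (1S,2R,5R)-2-hydroxy-2-methyl-4,4-bis(phenylsulfonyl)-5-(prop-1-en-2-yl)cyclopentane-1-carbaldehyde
Product: 9 (1R,2R,3R)-2-(hydroxymethyl)-1-methyl-4,4-bis(phenylsulfonyl)-3-(prop-1-en-2-yl)cyclopentan-1-ol
Conditions: NaBH4, MeOH/CH2Cl2, −20 °C
Reagents that add atoms: none
Why: Chemoselective hydride reduction of the aldehyde; as a 1,3-diol the array can no longer undergo retro-aldol, retro-Michael or epimerisation, and no stereocentre is touched (the descriptor at C2 changes only through priorities).

Step 5
Reactants: 9 (1R,2R,3R)-2-(hydroxymethyl)-1-methyl-4,4-bis(phenylsulfonyl)-3-(prop-1-en-2-yl)cyclopentan-1-ol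
Product: 10 (1R,2R,3R)-2-(hydroxymethyl)-1-methyl-3-(prop-1-en-2-yl)cyclopentan-1-ol
Conditions: Mg turnings (20 equiv), MeOH, rt → 50 °C; aq. NH4Cl
Reagents that add atoms: none
Why: Single-electron reductive desulfonylation, the standard way to remove both sulfonyl groups from bis(sulfonyl)methane adducts; free hydroxyl groups and isolated alkenes are inert, and no leaving group sits β to the sulfonyl carbon.

Step 6
Reactants: 10 (1R,2R,3R)-2-(hydroxymethyl)-1-methyl-3-(prop-1-en-2-yl)cyclopentan-1-ol
Product: 11 (1S,2R,5R)-2-hydroxy-2-methyl-5-(prop-1-en-2-yl)cyclopentane-1-carbaldehyde
Conditions: TEMPO (10 mol %), PhI(OAc)2 (1.1 equiv), CH2Cl2, rt; crude 11 used at once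
Reagents that add atoms: none
Why: Oxoammonium-mediated oxidation is selective for the primary alcohol and stops at the aldehyde; the tertiary alcohol cannot be oxidised, and the α-centre already has the thermodynamically preferred trans arrangement.

Step 7
Reactants: 12 2-methylbenzene-1,3,5-triol; 13 2-methylpropanoyl chloride
Product: 14 2-methyl-1-(2,4,6-trihydroxy-3-methylphenyl)propan-1-one
Conditions: AlCl3 (4 equiv), CH2Cl2/MeNO2, 0 °C → rt; ice/aq. HCl
Reagents that add atoms: none
Why: Friedel–Crafts C-acylation of a highly activated arene; the two free positions of 12 are equivalent and the first acyl group deactivates the ring against a second acylation.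

Step 8
Reactants: 14 2-methyl-1-(2,4,6-trihydroxy-3-methylphenyl)propan-1-one; 15 3-methylbut-2-en-1-yl acetate
Product: 16 (6R)-3,5-dihydroxy-6-methyl-6-(3-methylbut-2-en-1-yl)-2-(2-methylpropanoyl)cyclohexa-2,4-dien-1-one
Conditions: Pd2(dba)3·CHCl3 (2.5 mol %), trans-N,N'-(cyclohexane-1,2-diyl)bis[2-(diphenylphosphanyl)benzamide] (7.5 mol %, of the handedness that delivers the (6R) product), K2CO3, 15 (1.0 equiv), THF, 0 °C → rt; extraction into aq. NaHCO3, then acidification
Reagents that add atoms: none
Why: Tsuji–Trost allylation run as a catalytic asymmetric dearomatisation: the phenolate of 14 attacks the unsubstituted terminus of the π-prenyl palladium complex through its methyl-bearing, more electron-rich ring carbon, while O-allylation is reversible under these conditions. The chiral pocket of the ligand distinguishes the two faces of that carbon (hydrogen-bonded ortho-hydroxyl flank against the ionised para-oxygen flank) and so sets the quaternary centre. The strongly acidic trione 16 is separated from aromatic C-prenyl by-products by bicarbonate extraction.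

Step 9
Reactants: 11 (1S,2R,5R)-2-hydroxy-2-methyl-5-(prop-1-en-2-yl)cyclopentane-1-carbaldehyde; 16 (6R)-3,5-dihydroxy-6-methyl-6-(3-methylbut-2-en-1-yl)-2-(2-methylpropanoyl)cyclohexa-2,4-dien-1-one
Product: 18 (6R)-3,5-dihydroxy-4-{[(1S,2R,5R)-2-hydroxy-2-methyl-5-(prop-1-en-2-yl)cyclopentyl]methyl}-6-methyl-6-(3-methylbut-2-en-1-yl)-2-(2-methylpropanoyl)cyclohexa-2,4-dien-1-one, via alkylidene trione 17 (not isolated)
Conditions: L-proline (10 mol %), diethyl 2,6-dimethyl-1,4-dihydropyridine-3,5-dicarboxylate (1.1 equiv), CH2Cl2, 0 °C → rt; neutral work-up
Reagents that add atoms: none
Why: Three-component reductive alkylation: Knoevenagel condensation of the vinylogous acid 16 (through its only ring C–H) with 11 gives the electron-poor alkylidene 17, which the dihydropyridine reduces at once by conjugate hydride transfer, so that bis-adduct formation should not compete. No stereocentre is formed; the three centres of 11 and the quaternary centre of 16 are carried through unchanged.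

## Compound list

1 | methacrolein (2-methylprop-2-enal) | C=C(C)C=O | starting material
2 | (formylmethylene)triphenylphosphorane | O=CC=P(c1ccccc1)(c1ccccc1)c1ccccc1 | starting material
3 | (E)-4-methylpenta-2,4-dienal | C=C(C)/C=C/C=O | intermediate
4 | bis(phenylsulfonyl)methane | O=S(=O)(CS(=O)(=O)c1ccccc1)c1ccccc1 | starting material
5 | chloroacetone (1-chloropropan-2-one) | CC(=O)CCl | starting material
6 | 4,4-bis(phenylsulfonyl)butan-2-one | CC(=O)CC(S(=O)(=O)c1ccccc1)S(=O)(=O)c1ccccc1 | intermediate
7 | (3R)-6-oxo-4,4-bis(phenylsulfonyl)-3-(prop-1-en-2-yl)heptanal (open-chain Michael adduct, carried as its catalyst enamine) | C=C(C)[C@@H](CC=O)C(S(=O)(=O)c1ccccc1)(S(=O)(=O)c1ccccc1)CC(C)=O | intermediate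
8 | (1S,2R,5R)-2-hydroxy-2-methyl-4,4-bis(phenylsulfonyl)-5-(prop-1-en-2-yl)cyclopentane-1-carbaldehyde | C=C(C)[C@@H]1C(S(=O)(=O)c2ccccc2)(S(=O)(=O)c2ccccc2)C[C@@](C)(O)[C@H]1C=O | intermediate
9 | (1R,2R,3R)-2-(hydroxymethyl)-1-methyl-4,4-bis(phenylsulfonyl)-3-(prop-1-en-2-yl)cyclopentan-1-ol | C=C(C)[C@@H]1C(S(=O)(=O)c2ccccc2)(S(=O)(=O)c2ccccc2)C[C@@](C)(O)[C@H]1CO | intermediate
10 | (1R,2R,3R)-2-(hydroxymethyl)-1-methyl-3-(prop-1-en-2-yl)cyclopentan-1-ol | C=C(C)[C@@H]1CC[C@@](C)(O)[C@H]1CO | intermediate
11 | (1S,2R,5R)-2-hydroxy-2-methyl-5-(prop-1-en-2-yl)cyclopentane-1-carbaldehyde | C=C(C)[C@@H]1CC[C@@](C)(O)[C@H]1C=O | intermediate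
12 | 2-methylbenzene-1,3,5-triol | Cc1c(O)cc(O)cc1O | starting material
13 | 2-methylpropanoyl chloride | CC(C)C(=O)Cl | starting material
14 | 2-methyl-1-(2,4,6-trihydroxy-3-methylphenyl)propan-1-one | CC(C)C(=O)c1c(O)c(C)c(O)cc1O | intermediate
15 | 3-methylbut-2-en-1-yl acetate | CC(=O)OCC=C(C)C | starting material
16 | (6R)-3,5-dihydroxy-6-methyl-6-(3-methylbut-2-en-1-yl)-2-(2-methylpropanoyl)cyclohexa-2,4-dien-1-one | C1=C(O)[C@@](C)(CC=C(C)C)C(=O)C(C(=O)C(C)C)=C1O | intermediate
17 | 3-hydroxy-4-{[2-hydroxy-2-methyl-5-(prop-1-en-2-yl)cyclopentyl]methylidene}-6-methyl-6-(3-methylbut-2-en-1-yl)-2-(2-methylpropanoyl)cyclohex-2-ene-1,5-dione (stereocentres as in 11 and 16, alkene geometry open) | C=C(C)[C@@H]1CC[C@@](C)(O)[C@H]1C=C2C(=O)[C@@](C)(CC=C(C)C)C(=O)C(C(=O)C(C)C)=C2O | intermediate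
18 | (6R)-3,5-dihydroxy-4-{[(1S,2R,5R)-2-hydroxy-2-methyl-5-(prop-1-en-2-yl)cyclopentyl]methyl}-6-methyl-6-(3-methylbut-2-en-1-yl)-2-(2-methylpropanoyl)cyclohexa-2,4-dien-1-one | C=C(C)[C@@H]1CC[C@@](C)(O)[C@H]1CC1=C(O)[C@@](C)(CC=C(C)C)C(=O)C(C(=O)C(C)C)=C1O | target

## Step count and least certain steps

Total: 9 steps. Longest linear sequence: 6 steps (1 → 3 → 4 → 5 → 6 → 9; the branch through step 2 is equally long).

Step 3 (key step). Most likely to go wrong: the conjugate addition may stall or revert. A fully substituted carbanion flanked by two phenylsulfonyl groups must bond to a branched β-carbon, and this donor type is far less precedented than the unsubstituted bis-sulfone. A slow, reversible addition gives δ-attack at the unhindered methylene terminus, sulfinate loss and aldol dehydration time to compete. Fallback (stepwise construction of the same two bonds by known chemistry): setting out from 3 and 4, the unsubstituted sulfone 4 is added to the iminium ion of 3 under the amine of step 3 to give (R)-3-[bis(phenylsulfonyl)methyl]-4-methylpent-4-enal F1. The aldehyde is masked (HC(OMe)3, MeOH, pyridinium tosylate) as the dimethyl acetal of F1, F2. The remaining acidic C–H is alkylated with 5 (NaH, DMF) to give (5R)-7,7-dimethoxy-4,4-bis(phenylsulfonyl)-5-(prop-1-en-2-yl)heptan-2-one F3. Mild aqueous acid should liberate 7, and pyrrolidinium acetate (or the amine of step 3) should close it to 8, where the route is rejoined.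

Step 8. Most likely to go wrong: insufficient enantiofacial discrimination, because the two flanks of the nucleophilic carbon differ only through remote substituents. In addition, alkylation through the free ring carbon and a second prenylation of the product would lower the yield; the aromatic isomer is removed by extraction. Fallback (racemic fragment, separation of diastereomers after coupling): setting out from 14, prenylation with 15 under achiral Pd(PPh3)4 and K2CO3 should give the racemic 3,5-dihydroxy-6-methyl-6-(3-methylbut-2-en-1-yl)-2-(2-methylpropanoyl)cyclohexa-2,4-dien-1-one F6. F6 is taken through the conditions of step 9 with enantiopure 11, which should give 18 together with the (6S)-epimer of 18, F7. The two diastereomers are separated by preparative chromatography, and the route is rejoined at 18.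

Step 9. Most likely to go wrong: amine-induced retro-aldol opening or dehydration of the tertiary β-hydroxy aldehyde before the hindered α-branched aldehyde condenses. Fallback (tertiary hydroxyl protected so that the aldol cannot revert): setting out from 10, double silylation (Et3SiOTf, 2,6-lutidine) should give the bis(triethylsilyl) ether of 10, F8. Swern oxidation, which converts primary triethylsilyl ethers directly into aldehydes and leaves the tertiary one intact, should give (1S,2R,5R)-2-methyl-5-(prop-1-en-2-yl)-2-(triethylsilyloxy)cyclopentane-1-carbaldehyde F9 (identical with A9). Reductive alkylation of 16 with F9 under the conditions of step 9 should give the tertiary triethylsilyl ether of 18, F10, and HF·pyridine in THF should release 18.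

Step 1. Most likely to go wrong: a second olefination of the product by the ylide, and loss of the volatile, polymerisable dienal during isolation. Fallback (ester route with a non-volatile intermediate): setting out from 1, Horner–Wadsworth–Emmons reaction with triethyl phosphonoacetate (NaH, THF) should give ethyl (E)-4-methylpenta-2,4-dienoate F4. Reduction with i-Bu2AlH (CH2Cl2, −78 °C) should give (E)-4-methylpenta-2,4-dien-1-ol F5, and MnO2 in CH2Cl2 should deliver 3 as a solution that is used directly in step 3.

## Further compounds

F1 | step 3 | (R)-3-[bis(phenylsulfonyl)methyl]-4-methylpent-4-enal | C=C(C)[C@@H](CC=O)C(S(=O)(=O)c1ccccc1)S(=O)(=O)c1ccccc1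
F2 | step 3 | dimethyl acetal of F1, (R)-configured | C=C(C)[C@@H](CC(OC)OC)C(S(=O)(=O)c1ccccc1)S(=O)(=O)c1ccccc1
F3 | step 3 | (5R)-7,7-dimethoxy-4,4-bis(phenylsulfonyl)-5-(prop-1-en-2-yl)heptan-2-one | C=C(C)[C@@H](CC(OC)OC)C(S(=O)(=O)c1ccccc1)(S(=O)(=O)c1ccccc1)CC(C)=O
F4 | step 1 | ethyl (E)-4-methylpenta-2,4-dienoate | C=C(C)/C=C/C(=O)OCC
F5 | step 1 | (E)-4-methylpenta-2,4-dien-1-ol | C=C(C)/C=C/CO
F6 | step 8 | racemic 3,5-dihydroxy-6-methyl-6-(3-methylbut-2-en-1-yl)-2-(2-methylpropanoyl)cyclohexa-2,4-dien-1-one | C1=C(O)C(C)(CC=C(C)C)C(=O)C(C(=O)C(C)C)=C1O
F7 | step 8 | (6S)-3,5-dihydroxy-4-{[(1S,2R,5R)-2-hydroxy-2-methyl-5-(prop-1-en-2-yl)cyclopentyl]methyl}-6-methyl-6-(3-methylbut-2-en-1-yl)-2-(2-methylpropanoyl)cyclohexa-2,4-dien-1-one | C=C(C)[C@@H]1CC[C@@](C)(O)[C@H]1CC1=C(O)[C@](C)(CC=C(C)C)C(=O)C(C(=O)C(C)C)=C1O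
F8 | step 9 | bis(triethylsilyl) ether of 10 | C=C(C)[C@@H]1CC[C@@](C)(O[Si](CC)(CC)CC)[C@H]1CO[Si](CC)(CC)CC
F9 | step 9 | (1S,2R,5R)-2-methyl-5-(prop-1-en-2-yl)-2-(triethylsilyloxy)cyclopentane-1-carbaldehyde | C=C(C)[C@@H]1CC[C@@](C)(O[Si](CC)(CC)CC)[C@H]1C=O
F10 | step 9 | tertiary triethylsilyl ether of 18 | C=C(C)[C@@H]1CC[C@@](C)(O[Si](CC)(CC)CC)[C@H]1CC1=C(O)[C@@](C)(CC=C(C)C)C(=O)C(C(=O)C(C)C)=C1O
A1 | alternative 1 | (2S,3R)-3-(prop-1-en-2-yl)-2-[2,4,6-tris(methoxymethoxy)-3-methylbenzyl]cyclopentan-1-one | C=C(C)[C@@H]1CCC(=O)[C@H]1Cc1c(OCOC)c(C)c(OCOC)cc1OCOC
A2 | alternative 1 | cyclopent-2-en-1-one | O=C1C=CCC1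
A3 | alternative 1 | dimethyl(prop-1-en-2-yl)alumane | C=C(C)[Al](C)C
A4 | alternative 1 | 2-(bromomethyl)-1,3,5-tris(methoxymethoxy)-4-methylbenzene | COCOc1cc(OCOC)c(CBr)c(OCOC)c1C
A5 | alternative 1 | copper bis(trifluoromethanesulfonate) | [Cu+2].[O-]S(=O)(=O)C(F)(F)F.[O-]S(=O)(=O)C(F)(F)F
A6 | alternative 2 | cis-fused 6a-methyl-4-[2-(triethylsilyloxy)propan-2-yl]-3-[2,4,6-tris(methoxymethoxy)-3-methylphenyl]-3a,5,6,6a-tetrahydro-4H-cyclopenta[d]isoxazole (configuration as in the SMILES) | CC(C)(O[Si](CC)(CC)CC)[C@@H]1CC[C@@]2(C)ON=C(c3c(OCOC)c(C)c(OCOC)cc3OCOC)[C@@H]12
A7 | alternative 2 | 2,4,6-tris(methoxymethoxy)-3-methylbenzonitrile oxide | COCOc1cc(OCOC)c(C#[N+][O-])c(OCOC)c1C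
A8 | alternative 2 | triethyl{[2-((1R)-3-methylcyclopent-2-en-1-yl)propan-2-yl]oxy}silane | CC(C)(O[Si](CC)(CC)CC)[C@@H]1CCC(C)=C1
A9 | alternative 3 | (1S,2R,5R)-2-methyl-5-(prop-1-en-2-yl)-2-(triethylsilyloxy)cyclopentane-1-carbaldehyde | C=C(C)[C@@H]1CC[C@@](C)(O[Si](CC)(CC)CC)[C@H]1C=O
A10 | alternative 3 | 2,3-epoxy-p-menth-8-en-1-yl triethylsilyl ether, epoxide cis to the silyloxy group and trans to isopropenyl (configuration as in the SMILES) | C=C(C)[C@@H]1CC[C@@](C)(O[Si](CC)(CC)CC)[C@H]2O[C@@H]12
A11 | alternative 3 | methylaluminium bis(4-bromo-2,6-di-tert-butylphenoxide) | C[Al](Oc1c(cc(Br)cc1C(C)(C)C)C(C)(C)C)Oc1c(cc(Br)cc1C(C)(C)C)C(C)(C)C
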